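**Plan**

- Retrosynthesis: the acid is unmasked from its methyl ester. The C3a–C7a ring-fusion bond and the C4–C5 bond between the two quaternary carbons are then cut together (retro-[4+2]), which opens both rings to one acyclic pentaenoate. That chain is cut at its enoate double bond, at its (Z)-trisubstituted alkene and three times in the phenyl triene, back to methyl (R)-3-hydroxy-2-methylpropanoate.
- Enabling feature: the cyclohexene ring C3a–C4–C5–C6=C7–C7a has its double bond opposite the fusion bond (a Diels–Alder retron). The cyclopentene C2=C3 alkene is a ready-made cis tether of three atoms (C3, C2, C1) between dienophile carbon C3a and diene terminus C7a.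
- Forward: the chain is grown by olefinations outward from the methyl-bearing carbon (phenyl triene arm first, then the (Z)-enoate, then the dienoate). Cyclopentene and cyclohexene then arise together in one intramolecular cycloaddition, and ester cleavage ends the route.
- Stereochemistry: C1 is bought. C3a, C7a and the vicinal quaternary C4 and C5 are all relayed from it in the cycloaddition through alkene geometry, endo approach and allylic strain.

Key step: step 13

Remark: ring positions are numbered as in 1H-indene (C1 methyl-bearing, C3a and C7a ring fusion, C4 carboxyl-bearing, C5 styryl-bearing); the three phosphorus ylides, the two phosphonates and the hydroxy ester used as starting materials are taken to be catalogue compounds.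

**Route**

Step 1
Reactants: 1 methyl (R)-3-hydroxy-2-methylpropanoate
Product: 2 methyl (R)-3-[(tert-butyldimethylsilyl)oxy]-2-methylpropanoate
Conditions: TBSCl, imidazole, DMF, 0 °C → rt
Reagents that add atoms: tert-butyldimethylsilyl chloride, CC(C)(C)[Si](C)(C)Cl
Why: Imidazole-promoted silylation of a primary alcohol masks the hydroxyl arm while the ester arm is elaborated, and the stereocentre is not touched.

Step 2
Reactants: 2 methyl (R)-3-[(tert-butyldimethylsilyl)oxy]-2-methylpropanoate
Product: 3 (R)-3-[(tert-butyldimethylsilyl)oxy]-2-methylpropanal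
Conditions: i-Bu2AlH (1.1 equiv), CH2Cl2, −78 °C; aqueous work-up
Reagents that add atoms: none
Why: Partial ester reduction with i-Bu2AlH stops at the aluminium hemiacetal at −78 °C and releases the aldehyde on work-up, and the aldehyde is carried on crude so that its α-stereocentre should not epimerise.

Step 3
Reactants: 3 (R)-3-[(tert-butyldimethylsilyl)oxy]-2-methylpropanal; 4 2-(triphenylphosphoranylidene)propanal
Product: 5 (S,E)-5-[(tert-butyldimethylsilyl)oxy]-2,4-dimethylpent-2-enal
Conditions: toluene, 100 °C
Reagents that add atoms: none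
Why: Wittig olefination with a formyl-stabilised ylide should give the (E)-2-methyl enal directly, and the weakly basic ylide should leave the α-stereocentre intact.

Step 4
Reactants: 5 (S,E)-5-[(tert-butyldimethylsilyl)oxy]-2,4-dimethylpent-2-enal; 6 2-(triphenylphosphoranylidene)butanal
Product: 7 (2E,4E,6S)-7-[(tert-butyldimethylsilyl)oxy]-2-ethyl-4,6-dimethylhepta-2,4-dienal
Conditions: toluene, 110 °C
Reagents that add atoms: none
Why: A second Wittig homologation with the ethyl-substituted formyl ylide should set the (E)-trisubstituted C2=C3 bond (ethyl cis to the chain, formyl trans), the more hindered and less electrophilic dienal product being slower to react further.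

Step 5
Reactants: 7 (2E,4E,6S)-7-[(tert-butyldimethylsilyl)oxy]-2-ethyl-4,6-dimethylhepta-2,4-dienal; 8 diethyl benzylphosphonate
Product: 9 tert-butyl{[(2S,3E,5E,7E)-6-ethyl-2,4-dimethyl-8-phenylocta-3,5,7-trien-1-yl]oxy}dimethylsilane
Conditions: NaN(SiMe3)2, THF, −78 → 0 °C
Reagents that add atoms: none
Why: Horner–Wadsworth–Emmons olefination with the benzylphosphonate anion should give the (E)-styryl double bond, the usual outcome for stabilised phosphonates, and completes the (E,E,E)-triene.

Step 6
Reactants: 9 tert-butyl{[(2S,3E,5E,7E)-6-ethyl-2,4-dimethyl-8-phenylocta-3,5,7-trien-1-yl]oxy}dimethylsilane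
Product: 10 (2S,3E,5E,7E)-6-ethyl-2,4-dimethyl-8-phenylocta-3,5,7-trien-1-ol
Conditions: HF·pyridine, pyridine, THF, 0 °C → rt
Reagents that add atoms: none
Why: Fluoride cleaves the primary silyl ether through the strong Si–F bond, and the pyridine buffer should keep the acid-sensitive phenyl triene intact.

Step 7
Reactants: 10 (2S,3E,5E,7E)-6-ethyl-2,4-dimethyl-8-phenylocta-3,5,7-trien-1-ol
Product: 11 (2S,3E,5E,7E)-6-ethyl-2,4-dimethyl-8-phenylocta-3,5,7-trienal
Conditions: Dess–Martin periodinane, NaHCO3, CH2Cl2, 0 °C; used at once without chromatography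
Reagents that add atoms: none
Why: Dess–Martin oxidation under bicarbonate buffer is a neutral, non-basic alcohol-to-aldehyde oxidation, chosen because the new aldehyde has an allylic α-hydrogen that base or heat could epimerise.

Step 8
Reactants: 12 methyl 2-[bis(2,2,2-trifluoroethoxy)phosphoryl]acetate
Product: 13 methyl 2-[bis(2,2,2-trifluoroethoxy)phosphoryl]butanoate
Conditions: NaH, THF/DMF, 0 °C → rt
Reagents that add atoms: iodoethane, CCI
Why: SN2 C-alkylation of the sodium phosphonoacetate enolate with iodoethane gives the α-ethyl Still–Gennari reagent, which is used as the racemate because its stereocentre is lost on olefination.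

Step 9
Reactants: 11 (2S,3E,5E,7E)-6-ethyl-2,4-dimethyl-8-phenylocta-3,5,7-trienal; 13 methyl 2-[bis(2,2,2-trifluoroethoxy)phosphoryl]butanoate
Product: 14 methyl (2Z,4S,5E,7E,9E)-2,8-diethyl-4,6-dimethyl-10-phenyldeca-2,5,7,9-tetraenoate
Conditions: KN(SiMe3)2 (slightly less than 13), 18-crown-6, THF, −78 °C
Reagents that add atoms: none
Why: In the Still–Gennari olefination the electron-poor bis(trifluoroethyl) phosphonate with a crown-separated potassium counter-ion eliminates fast from the kinetically formed adduct and should therefore give the (Z)-α-ethyl enoate, at a temperature where the labile α-stereocentre of the aldehyde should survive.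

Step 10
Reactants: 14 methyl (2Z,4S,5E,7E,9E)-2,8-diethyl-4,6-dimethyl-10-phenyldeca-2,5,7,9-tetraenoate
Product: 15 (2Z,4S,5E,7E,9E)-2,8-diethyl-4,6-dimethyl-10-phenyldeca-2,5,7,9-tetraen-1-ol
Conditions: i-Bu2AlH (2.5 equiv), CH2Cl2, −78 °C
Reagents that add atoms: none
Why: i-Bu2AlH reduces the conjugated ester in a 1,2-sense to the allylic alcohol without touching alkene geometry or the allylic stereocentre.

Step 11
Reactants: 15 (2Z,4S,5E,7E,9E)-2,8-diethyl-4,6-dimethyl-10-phenyldeca-2,5,7,9-tetraen-1-ol
Product: 16 (2Z,4S,5E,7E,9E)-2,8-diethyl-4,6-dimethyl-10-phenyldeca-2,5,7,9-tetraenal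
Conditions: MnO2 (excess), CH2Cl2, rt, dark
Reagents that add atoms: none
Why: MnO2 oxidises allylic alcohols selectively under neutral heterogeneous conditions, which should preserve both the (Z) geometry and the γ-stereocentre of the enal.

Step 12
Reactants: 16 (2Z,4S,5E,7E,9E)-2,8-diethyl-4,6-dimethyl-10-phenyldeca-2,5,7,9-tetraenal; 17 methyl 2-(triphenylphosphoranylidene)propanoate
Product: 18 methyl (2E,4Z,6S,7E,9E,11E)-4,10-diethyl-2,6,8-trimethyl-12-phenyldodeca-2,4,7,9,11-pentaenoate
Conditions: CH2Cl2, rt → 40 °C, dark; product kept cold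
Reagents that add atoms: none
Why: Wittig olefination with the ester-stabilised ylide should give the (E)-2-methyl enoate and needs no base, so the (4Z) alkene and the doubly allylic C6 stereocentre are not put at risk.

Step 13
Reactants: 18 methyl (2E,4Z,6S,7E,9E,11E)-4,10-diethyl-2,6,8-trimethyl-12-phenyldodeca-2,4,7,9,11-pentaenoate
Product: 19 methyl (1R,3aR,4R,5S,7aS)-3,5-diethyl-1,4,7-trimethyl-5-[(E)-2-phenylethenyl]-3a,4,5,7a-tetrahydro-1H-indene-4-carboxylate
Conditions: toluene (0.01 M, degassed), BHT (catalytic), 100 °C, dark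
Reagents that add atoms: none
Why: A concerted but asynchronous, suprafacial [4+2] cycloaddition joins the C2=C3 enoate bond of 18 to the C7=C8–C9=C10 diene, the C3–C7 bond (the later ring fusion) leading and the C2–C10 bond between the two future quaternary carbons following; the closest known reaction type is the thermal intramolecular Diels–Alder reaction of (E,E,E)-nona-2,7,9-trienoates, which gives trans-fused hydrindenes. The cyclopentene closes as the tether ring of a type 1 cycloaddition (C3 to C7 across the three-atom C4=C5–C6 tether, whose (Z) alkene already holds the two ends together), and the cyclohexene closes as the six-membered ring of the [4+2] process itself. The quaternary centres from C2 and C10 follow from the (2E) and (9E) geometries, so that the ester should end cis to styryl and methyl cis to ethyl. The trans relation of the two fusion hydrogens should follow from the transition state with the ester endo and the tether anti to the diene, favoured by secondary orbital overlap and because the C8 methyl group collides with the tether in the cis-fused alternative. The diene face is set by the C6 stereocentre, whose hydrogen eclipses C7=C8 to avoid allylic 1,3-strain with the C8 methyl, so that its methyl group points away from the dienophile and ends cis to the fusion hydrogen from C7. The step needs endo over exo selectivity and a cycloaddition faster than the [1,5]-hydrogen shift open to the (4Z)-dienoate, which the C8 methyl group and the preorganising (Z) tether of the substrate, helped by the lowest workable temperature, should secure.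

Step 14
Reactants: 19 methyl (1R,3aR,4R,5S,7aS)-3,5-diethyl-1,4,7-trimethyl-5-[(E)-2-phenylethenyl]-3a,4,5,7a-tetrahydro-1H-indene-4-carboxylate
Product: 20 (1R,3aR,4R,5S,7aS)-3,5-diethyl-1,4,7-trimethyl-5-[(E)-2-phenylethenyl]-3a,4,5,7a-tetrahydro-1H-indene-4-carboxylic acid (24-nor-spiculoic acid B)
Conditions: NaSC2H5, DMF, 90 °C; then cold 1 M HCl
Reagents that add atoms: none
Why: The thiolate attacks the unhindered methyl carbon of the ester (SN2 dealkylation), which should free the acid without any attack at a carbonyl group shielded by two adjacent quaternary carbons, and the product has no epimerisable stereocentre.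

**Compound list**

1 | methyl (R)-3-hydroxy-2-methylpropanoate | COC(=O)[C@H](C)CO | starting material
2 | methyl (R)-3-[(tert-butyldimethylsilyl)oxy]-2-methylpropanoate | COC(=O)[C@H](C)CO[Si](C)(C)C(C)(C)C | intermediate
3 | (R)-3-[(tert-butyldimethylsilyl)oxy]-2-methylpropanal | O=C[C@H](C)CO[Si](C)(C)C(C)(C)C | intermediate
4 | 2-(triphenylphosphoranylidene)propanal | CC(C=O)=P(c1ccccc1)(c1ccccc1)c1ccccc1 | starting material
5 | (S,E)-5-[(tert-butyldimethylsilyl)oxy]-2,4-dimethylpent-2-enal | CC(C)(C)[Si](C)(C)OC[C@@H](C)/C=C(\C)C=O | intermediate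
6 | 2-(triphenylphosphoranylidene)butanal | CCC(C=O)=P(c1ccccc1)(c1ccccc1)c1ccccc1 | starting material
7 | (2E,4E,6S)-7-[(tert-butyldimethylsilyl)oxy]-2-ethyl-4,6-dimethylhepta-2,4-dienal | CC(C)(C)[Si](C)(C)OC[C@@H](C)/C=C(\C)/C=C(\CC)C=O | intermediate
8 | diethyl benzylphosphonate | CCOP(=O)(Cc1ccccc1)OCC | starting material
9 | tert-butyl{[(2S,3E,5E,7E)-6-ethyl-2,4-dimethyl-8-phenylocta-3,5,7-trien-1-yl]oxy}dimethylsilane | CC(C)(C)[Si](C)(C)OC[C@@H](C)/C=C(\C)/C=C(\CC)/C=C/c1ccccc1 | intermediate
10 | (2S,3E,5E,7E)-6-ethyl-2,4-dimethyl-8-phenylocta-3,5,7-trien-1-ol | OC[C@@H](C)/C=C(\C)/C=C(\CC)/C=C/c1ccccc1 | intermediate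
11 | (2S,3E,5E,7E)-6-ethyl-2,4-dimethyl-8-phenylocta-3,5,7-trienal | O=C[C@@H](C)/C=C(\C)/C=C(\CC)/C=C/c1ccccc1 | intermediate
12 | methyl 2-[bis(2,2,2-trifluoroethoxy)phosphoryl]acetate | COC(=O)CP(=O)(OCC(F)(F)F)OCC(F)(F)F | starting material
13 | methyl 2-[bis(2,2,2-trifluoroethoxy)phosphoryl]butanoate (racemic) | CCC(C(=O)OC)P(=O)(OCC(F)(F)F)OCC(F)(F)F | intermediate
14 | methyl (2Z,4S,5E,7E,9E)-2,8-diethyl-4,6-dimethyl-10-phenyldeca-2,5,7,9-tetraenoate | CC/C(C(=O)OC)=C/[C@@H](C)/C=C(\C)/C=C(\CC)/C=C/c1ccccc1 | intermediate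
15 | (2Z,4S,5E,7E,9E)-2,8-diethyl-4,6-dimethyl-10-phenyldeca-2,5,7,9-tetraen-1-ol | CC/C(CO)=C/[C@@H](C)/C=C(\C)/C=C(\CC)/C=C/c1ccccc1 | intermediate
16 | (2Z,4S,5E,7E,9E)-2,8-diethyl-4,6-dimethyl-10-phenyldeca-2,5,7,9-tetraenal | CC/C(C=O)=C/[C@@H](C)/C=C(\C)/C=C(\CC)/C=C/c1ccccc1 | intermediate
17 | methyl 2-(triphenylphosphoranylidene)propanoate | COC(=O)C(C)=P(c1ccccc1)(c1ccccc1)c1ccccc1 | starting material
18 | methyl (2E,4Z,6S,7E,9E,11E)-4,10-diethyl-2,6,8-trimethyl-12-phenyldodeca-2,4,7,9,11-pentaenoate | CC/C(/C=C(\C)C(=O)OC)=C/[C@@H](C)/C=C(\C)/C=C(\CC)/C=C/c1ccccc1 | intermediate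
19 | methyl (1R,3aR,4R,5S,7aS)-3,5-diethyl-1,4,7-trimethyl-5-[(E)-2-phenylethenyl]-3a,4,5,7a-tetrahydro-1H-indene-4-carboxylate | CCC1=C[C@@H](C)[C@@H]2C(C)=C[C@@](/C=C/c3ccccc3)(CC)[C@](C)(C(=O)OC)[C@@H]12 | intermediate
20 | (1R,3aR,4R,5S,7aS)-3,5-diethyl-1,4,7-trimethyl-5-[(E)-2-phenylethenyl]-3a,4,5,7a-tetrahydro-1H-indene-4-carboxylic acid (24-nor-spiculoic acid B) | CCC1=C[C@@H](C)[C@@H]2C(C)=C[C@@](/C=C/c3ccccc3)(CC)[C@](C)(C(=O)O)[C@@H]12 | target

**Step count**

Total step count: 14. Longest linear sequence: 13 steps (steps 1–7 and 9–14); step 8 is a one-step reagent branch.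

**Steps most likely to fail**

Step 13. The cycloaddition may show too small a preference for the ester-endo, trans-fused transition state. The temperature that the hindered diene demands may also let a [1,5]-hydrogen shift of the (4Z)-dienoate, or decomposition of the polyene, outrun ring closure. The fallback sets out from 18 and comes back to the route at acid 20, so that steps 13 and 14 are both replaced. Ester 18 would be reduced with i-Bu2AlH (CH2Cl2, −78 °C) to (2E,4Z,6S,7E,9E,11E)-4,10-diethyl-2,6,8-trimethyl-12-phenyldodeca-2,4,7,9,11-pentaen-1-ol F1. MnO2 would oxidise this to (2E,4Z,6S,7E,9E,11E)-4,10-diethyl-2,6,8-trimethyl-12-phenyldodeca-2,4,7,9,11-pentaenal F2. The enal is a stronger dienophile that responds to Lewis acids, and it would be cyclised with Me2AlCl in CH2Cl2 at −78 to −20 °C, where the endo preference should be larger and the sigmatropic shift frozen out. This should give (1R,3aR,4R,5S,7aS)-3,5-diethyl-1,4,7-trimethyl-5-[(E)-2-phenylethenyl]-3a,4,5,7a-tetrahydro-1H-indene-4-carbaldehyde F3. Pinnick oxidation (NaClO2, NaH2PO4, 2-methyl-2-butene, t-BuOH/H2O) would then give 20.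

Step 9. The olefination may lose (Z) selectivity, or the α-methyl-β,γ-unsaturated aldehyde may epimerise or slip into conjugation under the basic conditions. The fallback sets out from 11 and comes back at enoate 14, forming the (Z) alkene by cross-coupling logic instead of a phosphonate olefination. Aldehyde 11 would be treated at −78 °C with (1-iodopropylidene)triphenylphosphorane F4, made in the flask from propyltriphenylphosphonium bromide (n-BuLi; I2; NaN(SiMe3)2), in a Stork–Zhao-type iodo-olefination. This should give the (Z)-vinyl iodide [(1E,3E,5E,7S,8Z)-3-ethyl-9-iodo-5,7-dimethylundeca-1,3,5,8-tetraen-1-yl]benzene F5. Palladium-catalysed methoxycarbonylation (Pd(OAc)2, PPh3, CO, MeOH, Et3N, DMF, 50 °C), which proceeds with retention of alkene geometry, would then deliver 14.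

Step 4. The formyl ylide may react too slowly with the hindered α-methyl enal, and the dienal product may be homologated a second time by the same ylide. The fallback sets out from 5 and comes back at dienal 7, replacing the one-step formyl-ylide homologation by olefination at the ester oxidation level followed by redox adjustment. Horner–Wadsworth–Emmons reaction of 5 with triethyl 2-phosphonobutanoate (NaH, THF, 0 °C) should give ethyl (2E,4E,6S)-7-[(tert-butyldimethylsilyl)oxy]-2-ethyl-4,6-dimethylhepta-2,4-dienoate F6, which cannot over-react. i-Bu2AlH would reduce it to (2E,4E,6S)-7-[(tert-butyldimethylsilyl)oxy]-2-ethyl-4,6-dimethylhepta-2,4-dien-1-ol F7, and MnO2 would oxidise that to 7.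

Further compounds
F1 | step 13 | (2E,4Z,6S,7E,9E,11E)-4,10-diethyl-2,6,8-trimethyl-12-phenyldodeca-2,4,7,9,11-pentaen-1-ol | CC/C(/C=C(\C)CO)=C/[C@@H](C)/C=C(\C)/C=C(\CC)/C=C/c1ccccc1
F2 | step 13 | (2E,4Z,6S,7E,9E,11E)-4,10-diethyl-2,6,8-trimethyl-12-phenyldodeca-2,4,7,9,11-pentaenal | CC/C(/C=C(\C)C=O)=C/[C@@H](C)/C=C(\C)/C=C(\CC)/C=C/c1ccccc1
F3 | step 13 | (1R,3aR,4R,5S,7aS)-3,5-diethyl-1,4,7-trimethyl-5-[(E)-2-phenylethenyl]-3a,4,5,7a-tetrahydro-1H-indene-4-carbaldehyde | CCC1=C[C@@H](C)[C@@H]2C(C)=C[C@@](/C=C/c3ccccc3)(CC)[C@](C)(C=O)[C@@H]12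
F4 | step 9 | (1-iodopropylidene)triphenylphosphorane | CCC(I)=P(c1ccccc1)(c1ccccc1)c1ccccc1
F5 | step 9 | [(1E,3E,5E,7S,8Z)-3-ethyl-9-iodo-5,7-dimethylundeca-1,3,5,8-tetraen-1-yl]benzene | CC/C(I)=C/[C@@H](C)/C=C(\C)/C=C(\CC)/C=C/c1ccccc1
F6 | step 4 | ethyl (2E,4E,6S)-7-[(tert-butyldimethylsilyl)oxy]-2-ethyl-4,6-dimethylhepta-2,4-dienoate | CC(C)(C)[Si](C)(C)OC[C@@H](C)/C=C(\C)/C=C(\CC)C(=O)OCC
F7 | step 4 | (2E,4E,6S)-7-[(tert-butyldimethylsilyl)oxy]-2-ethyl-4,6-dimethylhepta-2,4-dien-1-ol | CC(C)(C)[Si](C)(C)OC[C@@H](C)/C=C(\C)/C=C(\CC)CO
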